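**Plan**

- Retrosynthetic cuts: C3–Br goes back to a 3α-alcohol (inversion); the C8=C12 methylene and the missing C7 oxygen go back to a C7 ketone; C9–C11 to a benzylic copper reagent plus a C8=C9 enone; C4–C5 of ring A to a tertiary radical from a C3–C4 epoxide.
- Enabling feature: the methyl-bearing quaternary C10 of ring B lies opposite C7, and the gem-dimethyl C4 sits between the heteroatom carbon C3 and the fusion carbon C5. Ring B can therefore begin as a symmetric 4-alkyl-4-methylcyclohexa-2,5-dienone and C3–C4 as a 2,2-dimethyl epoxide in its side chain.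
- Forward order: ring B first (Robinson annulation, dehydrogenation), epoxidation of the side-chain alkene, ring A by titanocene radical cyclisation, then the arylmethyl unit at C9, C12 at C8, removal of the C7 oxygen, bromide for hydroxyl at C3, unmasking of the arene.
- Stereochemistry: C3 from the Shi epoxidation; C5 and C10 from C3 in the cyclisation (cis fusion by the tether, choice of enone arm by a chair with the C3 oxygen equatorial); C9 by hydride delivery to the convex face of the re-formed enone; C3–Br by SN2 inversion.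

Key step: step 4

Assumption: bicyclic compounds carry drimane numbering (ring A = C1–C5 and C10, ring B = C5–C10, C11 = CH2 on C9, C12 = carbon on C8), β is the face of the C10 methyl group, Ar = 4-(1,3-dioxolan-2-yl)-2,5-bis(methoxymethoxy)phenyl, and the D-fructose-derived ketone is taken to give the (R)-epoxide as it does with other 2-methylalk-2-enes.

**Route**

Step 1
Reactants: 1 2,6-dimethylhept-5-enal (racemic); 2 methyl vinyl ketone
Product: 4 4-methyl-4-(4-methylpent-3-en-1-yl)cyclohex-2-en-1-one (racemic), via keto aldehyde 3 (not isolated)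
Conditions: KOH (0.2 equiv), MeOH–H2O, 0 °C, slow addition of 2; then 65 °C
Reagents that add atoms: none
Why: Robinson annulation, in which the enolate of the α-branched aldehyde adds to the enone (Michael addition) and the methyl ketone then closes onto the aldehyde by aldol condensation, creating the quaternary carbon (future C10) as a racemate that becomes achiral in step 2.

Step 2
Reactants: 4 4-methyl-4-(4-methylpent-3-en-1-yl)cyclohex-2-en-1-one
Product: 5 4-methyl-4-(4-methylpent-3-en-1-yl)cyclohexa-2,5-dien-1-one
Conditions: IBX (2.5 equiv), DMSO–fluorobenzene, 70 °C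
Reagents that add atoms: none
Why: IBX dehydrogenation of the enone through its dienol gives the cross-conjugated dienone, which cannot aromatise because C4 is quaternary, and the isolated trisubstituted alkene is not attacked.

Step 3
Reactants: 5 4-methyl-4-(4-methylpent-3-en-1-yl)cyclohexa-2,5-dien-1-one
Product: 6 4-[2-((2R)-3,3-dimethyloxiran-2-yl)ethyl]-4-methylcyclohexa-2,5-dien-1-one
Conditions: D-fructose-derived ketone catalyst of the Shi epoxidation (0.3 equiv), KHSO5 (as Oxone, 2KHSO5·KHSO4·K2SO4), K2CO3, Bu4NHSO4 (cat.), Na2B4O7 buffer (pH about 10.5), MeCN–CH2(OMe)2, 0 °C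
Reagents that add atoms: potassium peroxymonosulfate, [K+].[O-]S(=O)(=O)OO
Why: Shi asymmetric epoxidation, in which the electrophilic chiral dioxirane reacts only with the electron-rich trisubstituted alkene and not with the dienone, and the catalyst face selectivity sets the (R)-configured carbon that becomes C3.

Step 4
Reactants: 6 4-[2-((2R)-3,3-dimethyloxiran-2-yl)ethyl]-4-methylcyclohexa-2,5-dien-1-one
Product: 7 cis-fused 3α-hydroxy-4,4,10β-trimethyl-Δ8-octalin-7-one (5β-H)
Conditions: Cp2TiCl2 (2.5 equiv), Zn dust (8 equiv), degassed THF, 25 °C (green Cp2TiCl, trivalent titanium); this solution added over 1 h to 6 in THF (0.01 M), 25 °C; 1 M aq. HCl work-up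
Reagents that add atoms: none
Why: Cp2TiCl (trivalent titanium) gives one electron to the epoxide and breaks the C4–O bond, so that the tertiary C4 radical with the titanoxy group on C3 adds to C5, the β-carbon of one enone arm, and a second Cp2TiCl reduces the α-keto radical to a titanium enolate that is protonated at C6 on work-up while the other arm (C7=O, C8=C9) survives. The closest known reaction type is the titanocene-mediated reductive epoxide opening with radical cyclisation onto α,β-unsaturated ketones; what this substrate adds is only the choice between two diastereotopic acceptor arms. Ring A closes by 6-exo-trig attack, forming C4–C5. C5 is controlled by the tether, which hangs from C10 and can reach C5 only on its own face, so the fusion is cis; C10 is controlled by the C3 stereocentre, because the chair transition state with the bulky titanoxy group equatorial leads to the arm that puts the C10 methyl and H-5 on the face opposite to the C3 oxygen. The step needs group selectivity between the two arms, secured by that equatorial preference of the single epoxide-derived centre, and chemoselectivity for cyclisation over reduction of the C4 radical, secured by the hindered tertiary radical, the activated dienone acceptor and slow addition at high dilution.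

Step 5
Reactants: 7 cis-fused 3α-hydroxy-4,4,10β-trimethyl-Δ8-octalin-7-one
Product: 8 cis-fused 3α-(tert-butyldimethylsilyloxy)-4,4,10β-trimethyl-Δ8-octalin-7-one (5β-H)
Conditions: TBSOTf, 2,6-lutidine, CH2Cl2, −78 → 0 °C
Reagents that add atoms: tert-butyldimethylsilyl triflate, CC(C)(C)[Si](C)(C)OS(=O)(=O)C(F)(F)F
Why: Silyl ether formation with the reactive silyl triflate masks the hindered C3 alcohol against the organometallic, hydride and acylation steps that follow, and no stereocentre is touched.

Step 6
Reactants: 9 2,5-dihydroxyterephthalaldehyde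
Product: 10 2,5-bis(methoxymethoxy)terephthalaldehyde
Conditions: MOMCl (3 equiv), i-Pr2NEt (4 equiv), CH2Cl2–DMF, 0 → 25 °C
Reagents that add atoms: chloromethyl methyl ether, COCCl
Why: Williamson-type O-alkylation of both phenols gives acetal ethers that withstand bases, organometallic reagents and hydrides and can be removed at the end without reductive conditions.

Step 7
Reactants: 10 2,5-bis(methoxymethoxy)terephthalaldehyde
Product: 11 4-(hydroxymethyl)-2,5-bis(methoxymethoxy)benzaldehyde
Conditions: NaBH4 (0.3 equiv), THF–EtOH, −20 °C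
Reagents that add atoms: none
Why: Borohydride reduction with a deficit of hydride stops largely at the mono-alcohol because the ring has lost one acceptor after the first reduction and the remaining aldehyde is less electrophilic, and diol and unchanged dialdehyde are separable.

Step 8
Reactants: 11 4-(hydroxymethyl)-2,5-bis(methoxymethoxy)benzaldehyde
Product: 12 4-(chloromethyl)-2,5-bis(methoxymethoxy)benzaldehyde
Conditions: PPh3, N-chlorosuccinimide, THF, 0 → 25 °C
Reagents that add atoms: N-chlorosuccinimide, O=C1CCC(=O)N1Cl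
Why: Appel-type chlorination through the alkoxyphosphonium ion converts the benzylic alcohol into the chloride under neutral conditions that spare the aldehyde and the MOM ethers.

Step 9
Reactants: 12 4-(chloromethyl)-2,5-bis(methoxymethoxy)benzaldehyde
Product: 13 2-[4-(chloromethyl)-2,5-bis(methoxymethoxy)phenyl]-1,3-dioxolane
Conditions: Me3SiOCH2CH2OSiMe3, TMSOTf (2 mol %), CH2Cl2, −78 → −30 °C; pyridine quench
Reagents that add atoms: 1,2-bis(trimethylsilyloxy)ethane, C[Si](C)(C)OCCO[Si](C)(C)C
Why: Aprotic acetalisation with the bis-silyl ether of ethylene glycol, driven by formation of the Si–O–Si bond, gives the dioxolane at low temperature without a protic acid that would cleave the MOM ethers.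

Step 10
Reactants: 8 cis-fused 3α-(tert-butyldimethylsilyloxy)-4,4,10β-trimethyl-Δ8-octalin-7-one; 13 2-[4-(chloromethyl)-2,5-bis(methoxymethoxy)phenyl]-1,3-dioxolane
Product: 15 cis-fused 9β-(ArCH2)-3α-(TBSO)-7-(trimethylsilyloxy)-4,4,10β-trimethyl-Δ7-octalin (5β-H; 9α-H), via benzylic Grignard reagent 14 (not isolated)
Conditions: 13 (2 equiv), Mg turnings, THF, 0 °C, slow addition; then CuBr·SMe2 (0.2 equiv), TMSCl (3 equiv), 8, THF, −78 → −40 °C; Et3N, cold aq. NaHCO3
Reagents that add atoms: chlorotrimethylsilane, C[Si](C)(C)Cl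
Why: Copper-catalysed, TMSCl-accelerated conjugate addition of the benzylic Grignard reagent forms C9–C11 and traps the enolate regiospecifically as the C7 silyl enol ether; attack is expected on the convex β face, but the C9 configuration is erased in step 11.

Step 11
Reactants: 15 cis-fused 9β-(ArCH2)-3α-(TBSO)-7-(trimethylsilyloxy)-4,4,10β-trimethyl-Δ7-octalin
Product: 16 cis-fused 9-(ArCH2)-3α-(TBSO)-4,4,10β-trimethyl-Δ8-octalin-7-one (5β-H)
Conditions: Pd(OAc)2 (1.1 equiv), MeCN, 25 °C
Reagents that add atoms: none
Why: Saegusa–Ito oxidation, in which palladation of the silyl enol ether at C8 and β-hydride elimination of H-9 restore the C8=C9 enone, now with the arylmethyl group on C9.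

Step 12
Reactants: 16 cis-fused 9-(ArCH2)-3α-(TBSO)-4,4,10β-trimethyl-Δ8-octalin-7-one
Product: 17 cis-fused 9α-(ArCH2)-7-(dimethylphenylsilyloxy)-3α-(TBSO)-4,4,10β-trimethyl-Δ7-octalin (5β-H; 9β-H)
Conditions: [(Ph3P)CuH]6 (5 mol %), PhMe2SiH (1.5 equiv), toluene, 25 °C
Reagents that add atoms: dimethylphenylsilane, C[SiH](C)c1ccccc1
Why: Copper hydride-catalysed conjugate hydrosilylation delivers hydride to C9 on the convex β face (the face of H-5 and the C10 methyl, away from ring A, with axial attack anti to the C10–C1 bond), which sets C9 with H β and the arylmethyl group α and stores the enolate regiospecifically as the C7=C8 silyl enol ether.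

Step 13
Reactants: 17 cis-fused 9α-(ArCH2)-7-(dimethylphenylsilyloxy)-3α-(TBSO)-4,4,10β-trimethyl-Δ7-octalin
Product: 20 cis-fused 9α-(ArCH2)-3α-(TBSO)-4,4,10β-trimethyl-8-methylenedecalin-7-one (5β-H; 9β-H), via Mannich base 18 (not isolated), via trimethylammonium iodide 19 (not isolated)
Conditions: [CH2=NMe2]I, CH2Cl2, 25 °C; MeI, 25 °C; aq. NaHCO3–CH2Cl2, 25 °C
Reagents that add atoms: N,N-dimethylmethyleneiminium iodide, C=[N+](C)C.[I-]
Why: Mannich reaction of the silyl enol ether attaches C12 at C8 only, and N-methylation followed by mild base-induced loss of trimethylamine gives the exocyclic enone (α-methylenation) under conditions too weak to deprotonate the adjacent C9 stereocentre.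

Step 14
Reactants: 20 cis-fused 9α-(ArCH2)-3α-(TBSO)-4,4,10β-trimethyl-8-methylenedecalin-7-one
Product: 21 cis-fused 9α-(ArCH2)-3α-(TBSO)-4,4,10β-trimethyl-8-methylenedecalin-7α-ol (5β-H; 9β-H)
Conditions: NaBH4, CeCl3·7H2O, MeOH–THF, −78 °C
Reagents that add atoms: none
Why: Luche reduction gives 1,2-reduction of the α-methylene ketone without conjugate reduction; axial attack on the convex face should give mainly the 7α-alcohol, and either C7 epimer serves because C7 becomes CH2 in step 16.

Step 15
Reactants: 21 cis-fused 9α-(ArCH2)-3α-(TBSO)-4,4,10β-trimethyl-8-methylenedecalin-7α-ol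
Product: 22 7α-formate of 21
Conditions: HCO2Ac (acetic formic anhydride), pyridine, CH2Cl2, 0 °C
Reagents that add atoms: acetic formic anhydride, CC(=O)OC=O
Why: O-Formylation of the secondary allylic alcohol with the mixed anhydride installs both the leaving group and the internal hydride source for the next step.

Step 16
Reactants: 22 7α-formate of 21
Product: 23 cis-fused 9α-(ArCH2)-3α-(TBSO)-4,4,10β-trimethyl-8-methylenedecalin (5β-H; 9β-H)
Conditions: Pd(OAc)2 (5 mol %), n-Bu3P (5 mol %), 1,4-dioxane, 25 → 80 °C
Reagents that add atoms: none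
Why: Tsuji–Mandai formate reduction, in which zerovalent palladium ionises the allylic formate to a π-allyl complex over C7–C8–C12 and, after loss of CO2, hydride is delivered to the more substituted terminus C7 (favoured with n-Bu3P), so C7 is deoxygenated and the exocyclic C8=C12 alkene is kept.

Step 17
Reactants: 23 cis-fused 9α-(ArCH2)-3α-(TBSO)-4,4,10β-trimethyl-8-methylenedecalin
Product: 24 cis-fused 9α-(ArCH2)-4,4,10β-trimethyl-8-methylenedecalin-3α-ol (5β-H; 9β-H)
Conditions: Bu4NF, THF, 50 °C
Reagents that add atoms: none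
Why: Fluoride-induced cleavage of the silyl ether, driven by Si–F bond formation, frees the C3 alcohol while MOM ethers, dioxolane and alkene are inert.

Step 18
Reactants: 24 cis-fused 9α-(ArCH2)-4,4,10β-trimethyl-8-methylenedecalin-3α-ol
Product: 25 cis-fused 9α-(ArCH2)-3β-bromo-4,4,10β-trimethyl-8-methylenedecalin (5β-H; 9β-H)
Conditions: CBr4, P(n-Oct)3, toluene, 70 °C
Reagents that add atoms: tetrabromomethane, BrC(Br)(Br)Br
Why: Appel reaction, in which the alcohol (axial in the conformer that keeps the C9 side chain equatorial) is activated as an alkoxyphosphonium ion and displaced by bromide in an SN2 step with inversion to the equatorial 3β-bromide, the small nucleophilic trialkylphosphine and the non-polar solvent favouring substitution over ionisation at this neopentyl-type carbon.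

Step 19
Reactants: 25 cis-fused 9α-(ArCH2)-3β-bromo-4,4,10β-trimethyl-8-methylenedecalin
Product: 26 target
Conditions: TMSOTf, 2,2′-bipyridyl, CH2Cl2, 0 → 25 °C; then degassed H2O
Reagents that add atoms: water, O
Why: The silyl triflate–bipyridyl pair converts both aryl MOM ethers and the dioxolane into bipyridinium intermediates that water hydrolyses to the free phenols and the aldehyde, with no free strong acid present that could protonate the exocyclic alkene or ionise the bromide.

**Compound list**

1 | 2,6-dimethylhept-5-enal (racemic) | CC(C)=CCCC(C)C=O | starting material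
2 | methyl vinyl ketone | CC(=O)C=C | starting material
3 | 2,6-dimethyl-2-(3-oxobutyl)hept-5-enal (racemic) | CC(C)=CCCC(C)(C=O)CCC(C)=O | intermediate (not isolated)
4 | 4-methyl-4-(4-methylpent-3-en-1-yl)cyclohex-2-en-1-one (racemic) | CC(C)=CCCC1(C)CCC(=O)C=C1 | intermediate
5 | 4-methyl-4-(4-methylpent-3-en-1-yl)cyclohexa-2,5-dien-1-one | CC(C)=CCCC1(C)C=CC(=O)C=C1 | intermediate
6 | 4-[2-((2R)-3,3-dimethyloxiran-2-yl)ethyl]-4-methylcyclohexa-2,5-dien-1-one | CC1(C)O[C@@H]1CCC1(C)C=CC(=O)C=C1 | intermediate
7 | (4aR,7R,8aS)-7-hydroxy-4a,8,8-trimethyl-4a,5,6,7,8,8a-hexahydronaphthalen-2(1H)-one (3α-OH, 5β-H, 10β-CH3, C7=O, C8=C9) | O=C1C[C@@H]2C(C)(C)[C@H](O)CC[C@]2(C)C=C1 | intermediate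
8 | 3α-O-tert-butyldimethylsilyl ether of 7 | O=C1C[C@@H]2C(C)(C)[C@H](O[Si](C)(C)C(C)(C)C)CC[C@]2(C)C=C1 | intermediate
9 | 2,5-dihydroxyterephthalaldehyde | O=Cc1cc(O)c(C=O)cc1O | starting material
10 | 2,5-bis(methoxymethoxy)terephthalaldehyde | O=Cc1cc(OCOC)c(C=O)cc1OCOC | intermediate
11 | 4-(hydroxymethyl)-2,5-bis(methoxymethoxy)benzaldehyde | OCc1cc(OCOC)c(C=O)cc1OCOC | intermediate
12 | 4-(chloromethyl)-2,5-bis(methoxymethoxy)benzaldehyde | ClCc1cc(OCOC)c(C=O)cc1OCOC | intermediate
13 | 2-[4-(chloromethyl)-2,5-bis(methoxymethoxy)phenyl]-1,3-dioxolane | ClCc1cc(OCOC)c(C2OCCO2)cc1OCOC | intermediate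
14 | {[4-(1,3-dioxolan-2-yl)-2,5-bis(methoxymethoxy)phenyl]methyl}magnesium chloride | Cl[Mg]Cc1cc(OCOC)c(C2OCCO2)cc1OCOC | intermediate (not isolated)
15 | C7 trimethylsilyl enol ether, 3α-OTBS, 9β-CH2Ar (expected C9 epimer, erased in step 11), 5β-H, 10β-CH3 | C1=C(O[Si](C)(C)C)C[C@@H]2C(C)(C)[C@H](O[Si](C)(C)C(C)(C)C)CC[C@]2(C)[C@H]1Cc3cc(OCOC)c(C4OCCO4)cc3OCOC | intermediate
16 | 9-(ArCH2)-Δ8-7-ketone, 3α-OTBS, 5β-H, 10β-CH3 | O=C1C[C@@H]2C(C)(C)[C@H](O[Si](C)(C)C(C)(C)C)CC[C@]2(C)C(Cc3cc(OCOC)c(C4OCCO4)cc3OCOC)=C1 | intermediate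
17 | C7 dimethylphenylsilyl enol ether (C7=C8), 3α-OTBS, 9α-CH2Ar, 9β-H, 5β-H, 10β-CH3 | C1=C(O[Si](C)(C)c5ccccc5)C[C@@H]2C(C)(C)[C@H](O[Si](C)(C)C(C)(C)C)CC[C@]2(C)[C@@H]1Cc3cc(OCOC)c(C4OCCO4)cc3OCOC | intermediate
18 | 8-(dimethylaminomethyl)-7-ketone (C8 epimers), otherwise as 17 | CN(C)CC1C(=O)C[C@@H]2C(C)(C)[C@H](O[Si](C)(C)C(C)(C)C)CC[C@]2(C)[C@@H]1Cc3cc(OCOC)c(C4OCCO4)cc3OCOC | intermediate (not isolated)
19 | 8-(trimethylammoniomethyl)-7-ketone iodide (C8 epimers) | C[N+](C)(C)CC1C(=O)C[C@@H]2C(C)(C)[C@H](O[Si](C)(C)C(C)(C)C)CC[C@]2(C)[C@@H]1Cc3cc(OCOC)c(C4OCCO4)cc3OCOC.[I-] | intermediate (not isolated)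
20 | 8-methylene-7-ketone, 3α-OTBS, 9α-CH2Ar, 9β-H, 5β-H, 10β-CH3 | C=C1C(=O)C[C@@H]2C(C)(C)[C@H](O[Si](C)(C)C(C)(C)C)CC[C@]2(C)[C@@H]1Cc3cc(OCOC)c(C4OCCO4)cc3OCOC | intermediate
21 | 8-methylene-7α-ol (expected major C7 epimer), otherwise as 20 | C=C1[C@H](O)C[C@@H]2C(C)(C)[C@H](O[Si](C)(C)C(C)(C)C)CC[C@]2(C)[C@@H]1Cc3cc(OCOC)c(C4OCCO4)cc3OCOC | intermediate
22 | 7α-formate of 21 | C=C1[C@H](OC=O)C[C@@H]2C(C)(C)[C@H](O[Si](C)(C)C(C)(C)C)CC[C@]2(C)[C@@H]1Cc3cc(OCOC)c(C4OCCO4)cc3OCOC | intermediate
23 | 8-methylene decalin with C7 as CH2, 3α-OTBS, 9α-CH2Ar, 9β-H, 5β-H, 10β-CH3 | C=C1CC[C@@H]2C(C)(C)[C@H](O[Si](C)(C)C(C)(C)C)CC[C@]2(C)[C@@H]1Cc3cc(OCOC)c(C4OCCO4)cc3OCOC | intermediate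
24 | 3α-alcohol from 23 | C=C1CC[C@@H]2C(C)(C)[C@H](O)CC[C@]2(C)[C@@H]1Cc3cc(OCOC)c(C4OCCO4)cc3OCOC | intermediate
25 | 3β-bromide, arene still protected | C=C1CC[C@@H]2C(C)(C)[C@@H](Br)CC[C@]2(C)[C@@H]1Cc3cc(OCOC)c(C4OCCO4)cc3OCOC | intermediate
26 | 4-[(3β-bromo-4,4,10β-trimethyl-8-methylene-5βH-decalin-9α-yl)methyl]-2,5-dihydroxybenzaldehyde | C=C1CC[C@@H]2C(C)(C)[C@@H](Br)CC[C@]2(C)[C@@H]1Cc1cc(O)c(C=O)cc1O | target

**Step count and risks**

Total steps: 19. Longest linear sequence: 15 (steps 1–5 and 10–19); the arene fragment takes steps 6–9.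

Step 4. The cyclisation may discriminate poorly between the two enone arms, or titanium may reduce the C4 radical or attack the dienone before ring closure. In that case the radical is generated without a reducing metal. Epoxide 6 is opened with 48% aq. HBr in CH2Cl2 at −20 °C (Markovnikov opening, bromide on the tertiary carbon, C3–O untouched) to 4-[(3R)-4-bromo-3-hydroxy-4-methylpentyl]-4-methylcyclohexa-2,5-dien-1-one F1. The alcohol is silylated with TBSOTf and 2,6-lutidine to the silyl ether F2. Bu3SnH and AIBN (slow addition, benzene, 80 °C) then bring about the known tin hydride 6-exo radical cyclisation onto a cyclohexadienone, where the larger silyloxy group should strengthen the equatorial preference. This gives 8, at which the route is rejoined.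

Step 18. Substitution at the neopentyl-type C3 may lose to elimination towards C2, to methyl migration after ionisation, or may not start because of congestion around the axial oxygen. Activation and displacement are then separated. Alcohol 24 is converted with Tf2O and pyridine (CH2Cl2, −40 °C) into the 3α-trifluoromethanesulfonate F3, which is displaced by Bu4NBr in toluene at 0 → 25 °C (SN2 of a sulfonate by a soluble, non-basic bromide) to give 25.

Step 12. Hydride transfer to the hindered C9 may be too slow, may turn into 1,2-reduction, or may show poor facial selectivity.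

**Further compounds**

F1 | step 4 | 4-[(3R)-4-bromo-3-hydroxy-4-methylpentyl]-4-methylcyclohexa-2,5-dien-1-one | CC(C)(Br)[C@H](O)CCC1(C)C=CC(=O)C=C1
F2 | step 4 | 4-[(3R)-4-bromo-3-(tert-butyldimethylsilyloxy)-4-methylpentyl]-4-methylcyclohexa-2,5-dien-1-one | CC(C)(Br)[C@H](O[Si](C)(C)C(C)(C)C)CCC1(C)C=CC(=O)C=C1
F3 | step 18 | 3α-trifluoromethanesulfonate of 24 | C=C1CC[C@@H]2C(C)(C)[C@H](OS(=O)(=O)C(F)(F)F)CC[C@]2(C)[C@@H]1Cc3cc(OCOC)c(C4OCCO4)cc3OCOC
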